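The ratio I carried through this flask is second end groups plus scavenger charged, over twice the first end groups. Each reacted first end group frees one released group, and each scavenger takes up one of them; the scavenger is here the limiting reagent at 0.160 M against 0.20 M of first end groups. If the whole scavenger charge is used and every released group beyond that charge parks one second end group as idle adduct, free second end groups vanish at 90.0% reacted, which I call the parking knee.

| setting | north-east | south-west | north | flask |
|---|---|---|---|---|
| first end groups | 0.20 M | 0.20 M | 0.30 M | 0.20 M |
| second end groups | 0.20 M | 0.20 M | 0.20 M | 0.200 M |
| scavenger | 0.22 M | 0.35 M | 0.16 M | 0.160 M |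
| remark | run made earlier | run made earlier | run made earlier |  |
| time |  |  |  | 5.0 h |

| run | time / h | first end groups / % | links / % |
|---|---|---|---|
| north-east | 0.833 | 32.6 | 67.2 |
| north-east | 1.50 | 20.1 | 78.9 |
| north-east | 2.50 | 11.7 | 87.9 |
| north-east | 3.00 | 10.7 | 89.4 |
| south-west | 0.833 | 29.3 | 70.8 |
| south-west | 1.50 | 16.9 | 82.9 |
| south-west | 2.50 | 9.7 | 89.4 |
| south-west | 3.00 | 8.8 | 91.9 |
| north | 0.250 | 66.1 | 33.5 |
| north | 0.500 | 56.0 | 44.0 |
| north | 1.33 | 43.6 | 57.0 |
| north | 3.00 | 37.0 | 62.5 |

(standard deviation of a reading: 0.5 percentage points)

- amounts and yields of links count crystals too
- amounts and yields of released group count idle adduct too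
- given per volume of solution although it is solid: crystals
- the numbers in the tables scatter with a standard deviation of 0.5 percentage points
- candidate steps: first end groups + second end groups -> links + released group; second end groups + released group <-> idle adduct; scavenger + released group -> scavenged by-product; crystals <-> links
- the earlier runs do not show how much of second end groups is bound; that part of a forecast is a guess

- part of the first end groups that has reacted at 5.0 h
- share of the unused second end groups that is free and not bound as idle adduct, at 5.0 h

I bracketed the flask with two extreme versions. With parking perfectly tight, it stops at the knee. With the scavenger keeping up, equal end groups follow second-order decay, in which the reciprocal of the fraction left grows linearly with time. Scaling the last north-east reading then gives 93.3% reacted at 5.0 h, and this curve passes the knee at 3.24 h, earlier than the asked time. The north run, with a knee of 60.0%, read 63.0% reacted at 3.00 h, so parking there was tight but leaky. I therefore put the flask a little above its knee, and I had no grounds for the free share.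

The forecast gave 90.5% reacted and 42% free, adding “The free share is the guess”.

The flask gave 90.5% reacted and 29.1% free.

    first end groups + second end groups → links + released group (k = 0.386 M⁻¹ min⁻¹)
    second end groups + released group ⇌ idle adduct, settled at all times (K = 302 M⁻¹)
    scavenger + released group → scavenged by-product (k = 4.02 M⁻¹ min⁻¹)
    crystals ⇌ links, rate k4*(cs4 - [links]) while solid is left; crystals form when [links] > cs4 (solubility = 0.0980 M, k = 1.84 min⁻¹)

The flask's 90.5% lies 0.50 percentage points above its knee, with idle adduct at 0.0134 M and scavenger down to 0.262%. In the neighbouring flask, with scavenger cut to 0.096 M and the end groups and time held, the knee falls to 74.0%, while the scavenger-keeps-up mark stays at 93.3%. That neighbouring flask, its scavenger at 0%, gave 82.1% reacted, 8.1 points above its knee, with 8.53% of its unused second end groups free.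

The numbers in the tables stem from a simulated flask on assumed constants; the scatter is artificial.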